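## Retrosynthetic overview

1. Ring A is made last. The 3‑methylcyclohexenone is cut back by one carbon (C12) to a 2‑methylcyclopentenone. In the forward direction this is a one‑carbon ring expansion by 1,2‑shift of the alkenyl carbon C11.
2. Ring D (oxepane) comes from forming the C3–O bond between the C16‑OH and a C3=CH2 alkene by alkoxymercuration. Ring C (oxonene) comes from closing C6=C7 by RCM.
3. The C3–C6 chain is built in three bonds: C2–C3 by enol‑silane capture of the ring‑B oxocarbenium ion, C3=CH2 from CH2O, and C4–C5 by asymmetric allylboration.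
4. Ring B and the cyclopentenone come from a Pauson–Khand reaction of a propargyl acetal. Its cis alkene C1=C14 sits in a temporary dihydropyran, ring T (O, C2, C1, C14, C15, C16).
5. Ring T comes from Pd hydroalkoxylation of an allenyl ether followed by RCM. Ring order: T, then B plus the five‑membered pre‑A ring (T is opened afterwards), then C, D and A.

**Numbering.** Cladiellane numbering is used throughout.
- C1/C10 is the A/B ring fusion, and C2 and C9 flank the ring‑B oxygen.
- C3 carries Me and the oxepane O, C4 carries OAc, and the ring alkene is C6=C7(Me).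
- C11(Me)=C12–C13(=O) is the enone, followed by C14, C15(Me) and C16 (OCH2).
- The target is (1R,2S,3S,4R,6Z,9S,10S,14R,15R).

**Assumption.** But‑2‑ynal and enantiopure (R)‑2‑methylbut‑3‑en‑1‑ol are bought as catalogue items.

## Route

**Step 1**
Reactants: 1 but‑2‑ynal; 2 2‑methylallylmagnesium chloride
Product: 3 (S)‑2‑methylhept‑1‑en‑5‑yn‑4‑ol
Conditions: (−)‑Ipc2BOMe, 2, Et2O, −78 °C → rt; 1, −78 °C; then HOCH2CH2NH2
Reagents that add atoms: none
Why: Brown asymmetric allylboration through a closed chair transition state; the reagent derived from (+)‑α‑pinene gives the (S)‑carbinol when the aldehyde substituent outranks the allyl carbon, which sets C9.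

**Step 2**
Reactants: 4 (R)‑2‑methylbut‑3‑en‑1‑ol; 5 propargyl bromide
Product: 6 (R)‑3‑methyl‑4‑(prop‑2‑ynyloxy)but‑1‑ene
Conditions: NaH, Bu4NI (cat.), THF, 0 °C → rt
Reagents that add atoms: none
Why: Williamson ether synthesis on a primary alkoxide; the C15 stereocentre is not touched.

**Step 3**
Reactants: 6 (R)‑3‑methyl‑4‑(prop‑2‑ynyloxy)but‑1‑ene
Product: 7 (R)‑3‑methyl‑4‑(propa‑1,2‑dienyloxy)but‑1‑ene
Conditions: KOtBu (20 mol %), THF, 40 °C
Reagents that add atoms: none
Why: Base‑catalysed propargyl‑to‑allenyl ether isomerisation, driven by oxygen conjugation; the allylic C15–H is far too weakly acidic to be affected.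

**Step 4**
Reactants: 3 (S)‑2‑methylhept‑1‑en‑5‑yn‑4‑ol; 7 (R)‑3‑methyl‑4‑(propa‑1,2‑dienyloxy)but‑1‑ene
Product: 8 mixed acrolein acetal (2R,9S,15R), CH2=CH–CH(O–C9 unit)(O–CH2CH(Me)CH=CH2)
Conditions: Pd2(dba)3·CHCl3 (2.5 mol %), (R,R)‑DACH‑phenyl Trost ligand (6 mol %), Et3N (0.5 equiv), toluene, rt
Reagents that add atoms: none
Why: Asymmetric hydroalkoxylation of an alkoxyallene (Tsuji–Trost type); zerovalent palladium and a proton give an alkoxy‑π‑allyl complex, the alcohol attacks its oxygen‑bearing end, and the ligand sets the relay acetal centre C2 (the antipodal ligand gives the epimer).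

**Step 5**
Reactants: 8 mixed acrolein acetal
Product: 9 (3R,6R)‑3‑methyl‑6‑[(4S)‑2‑methylhept‑1‑en‑5‑yn‑4‑yloxy]‑3,6‑dihydro‑2H‑pyran (ring T; alkoxy group trans to methyl)
Conditions: first‑generation Grubbs catalyst RuCl2(=CHPh)(PCy3)2 (5 mol %), CH2Cl2 (0.02 M), rt
Reagents that add atoms: none
Why: Ring‑closing metathesis; this catalyst engages only the two monosubstituted vinyl groups (not the 1,1‑disubstituted alkene or the internal alkyne), the six‑membered ring forces the cis C1=C14 geometry, and the neutral medium keeps the kinetic acetal configuration.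

**Step 6**
Reactants: 9 dihydropyran acetal
Product: 11 tricyclic acetal enone (1S,2R,9S,14R,15R): 2‑methylcyclopentenone C10=C11(Me)–C13(=O) fused to ring B and ring T, via dicobalt hexacarbonyl complex 10 (not isolated)
Conditions: Co2(CO)8 (1.1 equiv), CH2Cl2, rt; then NMO (8 equiv), 0 °C → rt
Reagents that add atoms: dicobalt octacarbonyl (delivers one CO = C13), [Co].[Co].[C-]#[O+].[C-]#[O+].[C-]#[O+].[C-]#[O+].[C-]#[O+].[C-]#[O+].[C-]#[O+].[C-]#[O+]
Why: Intramolecular Pauson–Khand reaction of a 1,6‑enyne; the pseudo‑axial acetal oxygen delivers the alkyne to its own alkene face, which is anti to the C15 methyl, so syn addition to the cis alkene sets C1 and C14 with C2 and C15 on the same face of the five‑membered pre‑A ring (C9 joins that face when C10 is protonated in step 13), and the methallyl group lies on the convex face.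

**Step 7**
Reactants: 11 tricyclic acetal enone; 12 trimethyl(vinyloxy)silane
Product: 14 ring‑B acetaldehyde (1S,2R,9S,14R,15R) carrying C2–CH2CHO and a free C16‑OH, via C16 trimethylsilyl ether 13 (not isolated)
Conditions: 12 (3 equiv), TMSOTf (15 mol %), CH2Cl2, −78 → −40 °C; then 1 M HCl, THF, 0 °C
Reagents that add atoms: none
Why: Mukaiyama‑type C‑glycosidation; the silyl cation goes to the unhindered OCH2 oxygen (the other acetal oxygen is flanked by two branched carbons and deactivated by the enone), ring T opens to the ring‑B oxocarbenium ion, and the enol silane attacks its convex face anti to C14, setting C2 (H1/H2 trans, 2,5‑cis); aldehydes are inert under TMSOTf catalysis.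

**Step 8**
Reactants: 14 ring‑B acetaldehyde
Product: 15 2‑substituted acrolein (1S,2S,9S,14R,15R), C2–C(=CH2)–CHO
Conditions: 37 % aq. HCHO, pyrrolidine (10 mol %), EtCO2H (10 mol %), iPrOH, 40 °C
Reagents that add atoms: formaldehyde, C=O
Why: Organocatalytic α‑methylenation (enamine Mannich addition then amine elimination); only the aldehyde forms an enamine, and no stereocentre is made.

**Step 9**
Reactants: 15 2‑substituted acrolein; 16 allylmagnesium bromide
Product: 17 diol (1S,2S,4R,9S,14R,15R) with C3(=CH2)–C4H(OH)–CH2CH=CH2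
Conditions: (+)‑Ipc2BOMe, 16, Et2O, −78 °C → rt; 15, −78 °C (2.5 equiv of borane); then HOCH2CH2NH2
Reagents that add atoms: none
Why: Brown asymmetric allylboration; it is aldehyde‑selective at −78 °C (the hindered enone is untouched), and the reagent derived from (−)‑α‑pinene sets (4R) under reagent control.

**Step 10**
Reactants: 17 diol
Product: 18 (6Z)‑oxonene diol (1S,2S,4R,9S,14R,15R), ring C closed
Conditions: second‑generation Grubbs catalyst RuCl2(=CHPh)(PCy3)(H2IMes) (10 mol %), 1,4‑benzoquinone (20 mol %), CH2Cl2 (1 mM), reflux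
Reagents that add atoms: none
Why: Ring‑closing metathesis between the allyl and methallyl arms, which are held cis on ring B; ring strain allows only the Z trisubstituted alkene, and the hindered C3=CH2 group cannot give a viable ring.

**Step 11**
Reactants: 18 oxonene diol
Product: 20 tetracyclic alcohol (1S,2S,3S,4R,6Z,9S,14R,15R), ring D closed, via alkylmercury acetate 19 (not isolated)
Conditions: Hg(OAc)2 (1.1 equiv), CH2Cl2, 0 °C → rt; then Bu3SnH (5 equiv, 1 M), toluene, 0 °C → rt
Reagents that add atoms: none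
Why: Intramolecular Markovnikov alkoxymercuration followed by reductive demercuration; divalent mercury adds reversibly, and only C3=CH2 has a hydroxyl within reach. In the conformer with C=CH2 eclipsing C2–H (minimum A(1,3) strain), the C16‑OH reaches C3 from the C1 side, which gives (3S); concentrated stannane outruns radical cyclisation.

**Step 12**
Reactants: 20 tetracyclic alcohol
Product: 21 tetracyclic acetate (cyclopentenone stage)
Conditions: Ac2O, DMAP (cat.), pyridine, rt
Reagents that add atoms: acetic anhydride, CC(=O)OC(C)=O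
Why: DMAP‑catalysed acylation of the only remaining hydroxyl, with retention at C4.

**Step 13**
Reactants: 21 tetracyclic acetate
Product: 24 target CNP0320560.1, via C12‑silyl ketone 22 (not isolated), via deconjugated enone 23 (not isolated)
Conditions: TMSCHN2 (1.5 equiv), Sc(OTf)3 (10 mol %), CH2Cl2, −78 → 0 °C; 1 M HCl, THF, 0 °C; then DABCO (20 mol %), CH2Cl2, rt
Reagents that add atoms: (trimethylsilyl)diazomethane, C[Si](C)(C)C=[N+]=[N-]
Why: Proposed new method: one‑carbon insertion into a fully substituted Pauson–Khand cyclopentenone with exclusive 1,2‑shift of the alkenyl carbon. The diazo carbon adds to the Sc‑activated C13 carbonyl from the convex face, and on loss of N2 the sp2 carbon C11 migrates, because its π bond stabilises the electron‑deficient transition state and the competing C14 is a hindered secondary alkyl of low migratory aptitude, while strain of the bicyclo[3.3.0]octenone is released. Protodesilylation gives the C10=C11 deconjugated enone, whose doubly activated C12–H is removed by a mild amine that cannot touch C14–H, and γ‑protonation at C10 gives the cis A/B fusion (10S) and the conjugated 3‑methylcyclohexenone. The closest known reaction type is the Lewis‑acid‑promoted diazoalkane homologation of saturated cyclic ketones (Tiffeneau–Demjanov/Büchner–Curtius–Schlotterbeck type), which has not been shown on such ring‑fused tetrasubstituted enones.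

## Compound list

| No. | Name | SMILES | Role |
|---|---|---|---|
| 1 | but‑2‑ynal | CC#CC=O | starting material |
| 2 | 2‑methylallylmagnesium chloride | CC(=C)C[Mg]Cl | starting material |
| 3 | (S)‑2‑methylhept‑1‑en‑5‑yn‑4‑ol | O[C@@H](CC(C)=C)C#CC | intermediate |
| 4 | (R)‑2‑methylbut‑3‑en‑1‑ol | C=C[C@@H](C)CO | starting material |
| 5 | propargyl bromide | BrCC#C | starting material |
| 6 | (R)‑3‑methyl‑4‑(prop‑2‑ynyloxy)but‑1‑ene | C=C[C@@H](C)COCC#C | intermediate |
| 7 | (R)‑3‑methyl‑4‑(propa‑1,2‑dienyloxy)but‑1‑ene | C=C[C@@H](C)COC=C=C | intermediate |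
| 8 | mixed acrolein acetal (2R,9S,15R) | C=C[C@@H](C)CO[C@@H](C=C)O[C@@H](CC(C)=C)C#CC | intermediate |
| 9 | (3R,6R)‑3‑methyl‑6‑[(4S)‑2‑methylhept‑1‑en‑5‑yn‑4‑yloxy]‑3,6‑dihydro‑2H‑pyran | C[C@H]1CO[C@H](O[C@@H](CC(C)=C)C#CC)C=C1 | intermediate |
| 10 | dicobalt hexacarbonyl alkyne complex of 9 (written as components) | C[C@H]1CO[C@H](O[C@@H](CC(C)=C)C#CC)C=C1.[Co].[Co].[C-]#[O+].[C-]#[O+].[C-]#[O+].[C-]#[O+].[C-]#[O+].[C-]#[O+] | intermediate |
| 11 | tricyclic acetal enone (1S,2R,9S,14R,15R) | C[C@H]1CO[C@@H]2O[C@@H](CC(C)=C)C3=C(C)C(=O)[C@H]1[C@H]23 | intermediate |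
| 12 | trimethyl(vinyloxy)silane | C=CO[Si](C)(C)C | starting material |
| 13 | C16 trimethylsilyl ether of 14 | O=CC[C@H]1O[C@@H](CC(C)=C)C2=C(C)C(=O)[C@H]([C@@H](C)CO[Si](C)(C)C)[C@H]12 | intermediate |
| 14 | ring‑B acetaldehyde (1S,2R,9S,14R,15R) | O=CC[C@H]1O[C@@H](CC(C)=C)C2=C(C)C(=O)[C@H]([C@@H](C)CO)[C@H]12 | intermediate |
| 15 | 2‑substituted acrolein (1S,2S,9S,14R,15R) | O=CC(=C)[C@H]1O[C@@H](CC(C)=C)C2=C(C)C(=O)[C@H]([C@@H](C)CO)[C@H]12 | intermediate |
| 16 | allylmagnesium bromide | C=CC[Mg]Br | starting material |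
| 17 | diol (1S,2S,4R,9S,14R,15R) | O[C@@H](C(=C)[C@H]1O[C@@H](CC(C)=C)C2=C(C)C(=O)[C@H]([C@@H](C)CO)[C@H]12)CC=C | intermediate |
| 18 | (6Z)‑oxonene diol | O[C@@H]1C/C=C(/C)C[C@@H]2O[C@H](C1=C)[C@@H]3C2=C(C)C(=O)[C@@H]3[C@@H](C)CO | intermediate |
| 19 | alkylmercury acetate (C3–CH2HgOAc) | O[C@@H]1C/C=C(/C)C[C@@H]2O[C@H]3[C@@H]4C2=C(C)C(=O)[C@@H]4[C@@H](C)CO[C@@]13C[Hg]OC(C)=O | intermediate |
| 20 | tetracyclic alcohol (1S,2S,3S,4R,6Z,9S,14R,15R) | O[C@@H]1C/C=C(/C)C[C@@H]2O[C@H]3[C@@H]4C2=C(C)C(=O)[C@@H]4[C@@H](C)CO[C@@]13C | intermediate |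
| 21 | tetracyclic acetate (cyclopentenone stage) | CC(=O)O[C@@H]1C/C=C(/C)C[C@@H]2O[C@H]3[C@@H]4C2=C(C)C(=O)[C@@H]4[C@@H](C)CO[C@@]13C | intermediate |
| 22 | C12‑trimethylsilyl ring‑expanded ketone (C12 epimers) | CC(=O)O[C@@H]1C/C=C(/C)C[C@@H]2O[C@H]3[C@@H]4C2=C(C)C([Si](C)(C)C)C(=O)[C@@H]4[C@@H](C)CO[C@@]13C | intermediate |
| 23 | deconjugated (C10=C11) cyclohexenone | CC(=O)O[C@@H]1C/C=C(/C)C[C@@H]2O[C@H]3[C@@H]4C2=C(C)CC(=O)[C@@H]4[C@@H](C)CO[C@@]13C | intermediate |
| 24 | CNP0320560.1 (1R,2S,3S,4R,6Z,9S,10S,14R,15R) | CC(=O)O[C@@H]1C/C=C(/C)C[C@@H]2O[C@H]3[C@@H]4[C@H]2C(C)=CC(=O)[C@@H]4[C@@H](C)CO[C@@]13C | target |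

## Step count and risks

- Total step count: 13.
- Longest linear sequence: 12 steps (4 → 6 → 7 → 8 → 9 → 11 → 14 → 15 → 17 → 18 → 20 → 21 → 24).
- From step 7 until ring D is closed in step 11, C14 is an unlocked centre α to the ketone, so strong base is avoided throughout.

The three steps most likely to fail are these.

**1. Step 13 (the proposed new step).** The hindered enone may add the diazoalkane poorly, C14 may migrate in part, or C10 may be protonated from the wrong face. The fallback uses known chemistry, sets out from 21 and comes back at 24, and is a stepwise Saegusa‑type ring enlargement.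
- Conjugate hydrosilylation (Et3SiH, RhCl(PPh3)3) delivers hydride to C10 from the convex face and gives the regiodefined triethylsilyl enol ether F1.
- Simmons–Smith cyclopropanation (Et2Zn, CH2I2, 1.2 equiv, −20 °C) of this most electron‑rich alkene gives the siloxycyclopropane F2.
- FeCl3 in DMF opens the inner cyclopropane bond by one‑electron oxidation and gives the ring‑enlarged β‑chloro ketone F3.
- NaOAc in MeOH eliminates HCl to give 24.

**2. Step 7.** The Lewis acid may cleave the other acetal C–O bond and leave ring T intact. The fallback sets out from 11 and comes back at 14, and makes the choice by protecting‑group chemistry instead.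
- AcOH/THF/H2O hydrolyses 11 to the furanose lactol diol F4.
- TBSCl/imidazole silylates the primary C16 hydroxyl and so drains the lactol equilibrium into the silylated lactol F5.
- Ac2O/pyridine gives the anomeric acetate F6, in which acetate is the only ionisable group.
- BF3·OEt2 and 12 then give the silylated C‑glycoside aldehyde F7, again by convex‑face attack.
- HF·pyridine frees 14.

**3. Step 11.** The seven‑membered closure onto an electron‑poor, hindered alkene may be slow, and the demercuration radical may attack C6=C7. The fallback sets out from 18 and comes back at 20, and reverses the polarity of the ether closure.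
- Mukaiyama hydration (Co(acac)2, PhSiH3, O2, THF) of the 1,1‑disubstituted alkene gives the C3 tertiary alcohol triol F8.
- Tf2O/2,6‑lutidine at −78 °C forms the primary C16 triflate F9.
- The tertiary C3 hydroxyl displaces the triflate on warming and gives 20.

## Further compounds

F1 | step 13 | triethylsilyl enol ether (C11=C13–OSiEt3, 10S) | CC(=O)O[C@@H]1C/C=C(/C)C[C@@H]2O[C@H]3[C@@H]4[C@H]2C(C)=C(O[Si](CC)(CC)CC)[C@@H]4[C@@H](C)CO[C@@]13C
F2 | step 13 | siloxycyclopropane (C12 methylene added on the face of H1, H10 and H14) | CC(=O)O[C@@H]1C/C=C(/C)C[C@@H]2O[C@H]3[C@@H]4[C@H]2[C@@]5(C)C[C@@]5(O[Si](CC)(CC)CC)[C@@H]4[C@@H](C)CO[C@@]13C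
F3 | step 13 | ring‑enlarged β‑chloro ketone (C11 epimers) | CC(=O)O[C@@H]1C/C=C(/C)C[C@@H]2O[C@H]3[C@@H]4[C@H]2C(C)(Cl)CC(=O)[C@@H]4[C@@H](C)CO[C@@]13C
F4 | step 7 | furanose lactol diol (C2 anomers) | OC1O[C@@H](CC(C)=C)C2=C(C)C(=O)[C@H]([C@@H](C)CO)[C@H]12
F5 | step 7 | silylated lactol (C16‑OTBS, C2 anomers) | OC1O[C@@H](CC(C)=C)C2=C(C)C(=O)[C@H]([C@@H](C)CO[Si](C)(C)C(C)(C)C)[C@H]12
F6 | step 7 | anomeric acetate (C2 anomers) | CC(=O)OC1O[C@@H](CC(C)=C)C2=C(C)C(=O)[C@H]([C@@H](C)CO[Si](C)(C)C(C)(C)C)[C@H]12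
F7 | step 7 | silylated C‑glycoside aldehyde | O=CC[C@H]1O[C@@H](CC(C)=C)C2=C(C)C(=O)[C@H]([C@@H](C)CO[Si](C)(C)C(C)(C)C)[C@H]12
F8 | step 11 | C3 tertiary alcohol triol | O[C@@H]1C/C=C(/C)C[C@@H]2O[C@H]([C@@]1(C)O)[C@@H]3C2=C(C)C(=O)[C@@H]3[C@@H](C)CO
F9 | step 11 | primary C16 triflate | O[C@@H]1C/C=C(/C)C[C@@H]2O[C@H]([C@@]1(C)O)[C@@H]3C2=C(C)C(=O)[C@@H]3[C@@H](C)COS(=O)(=O)C(F)(F)F
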